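**Strategy.** Ring A (C1–C5, C10) holds the retron of a Diels–Alder adduct: C3 carries oxygen, the adjacent quaternary C4 carries methyl and carboxyl, and the C5–C10 bond is shared with ring B. Everything rests on an intramolecular Diels–Alder reaction of an acyclic polyene in which a (1E,3E)-1-acetoxy-4-methyldiene (C3=C2–C1=C10) is tied through C9–C8–C7–C6 to an (E)-2-methyl-2-enoate (C5=C4). One thermal step forms C3–C4 and C5–C10, closes rings A and B, and sets C3, C4, C5 and C10 from the single stereocentre C9. The residual C1=C2 alkene is then removed by internal redox isomerisation, and selectride reduction re-sets the axial C3 oxygen.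

Key step: step 14

Remark: labdane numbering is used for all compounds, cyclic or not (C17 = exocyclic methylene carbon, C18 = carboxyl carbon on C4 (α), C19 = methyl on C4 (β), C20 = methyl on C10 (β)); the sense of induction in step 8 is assumed to be selectable through the ligand enantiomer.

Step 1
Reactants: 1 tert-butyl(but-3-yn-1-yloxy)dimethylsilane
Product: 4 (2E)-5-{[tert-butyl(dimethyl)silyl]oxy}-3-methylpent-2-en-1-ol, via alkenylalane 2 (not isolated), via lithium alanate 3 (not isolated)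
Conditions: Me3Al, Cp2ZrCl2 (25 mol %), CH2Cl2, 0 °C to rt; then n-BuLi, THF, −78 °C; (CH2O)n, −78 °C to rt
Reagents that add atoms: trimethylaluminium C[Al](C)C; formaldehyde (as paraformaldehyde) C=O
Why: Negishi carboalumination adds Me–Al syn across the terminal alkyne with methyl on the internal carbon, and hydroxymethylation of the alanate with retention fixes the E-trisubstituted C13=C14 alkene of the side chain.

Step 2
Reactants: 4 (2E)-5-{[tert-butyl(dimethyl)silyl]oxy}-3-methylpent-2-en-1-ol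
Product: 5 (2E)-5-{[tert-butyl(dimethyl)silyl]oxy}-1-{[tert-butyl(diphenyl)silyl]oxy}-3-methylpent-2-ene
Conditions: t-BuPh2SiCl, imidazole, DMF, rt
Reagents that add atoms: tert-butyl(chloro)diphenylsilane CC(C)(C)[Si](Cl)(c1ccccc1)c1ccccc1
Why: Standard silylation of the primary allylic alcohol installs the silyl ether that is meant to last until the final step.

Step 3
Reactants: 5 (2E)-5-{[tert-butyl(dimethyl)silyl]oxy}-1-{[tert-butyl(diphenyl)silyl]oxy}-3-methylpent-2-ene
Product: 6 {[(2E)-5-bromo-3-methylpent-2-en-1-yl]oxy}(tert-butyl)diphenylsilane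
Conditions: Ph3PBr2, CH2Cl2, 0 °C to rt
Reagents that add atoms: dibromotriphenylphosphorane BrP(Br)(c1ccccc1)(c1ccccc1)c1ccccc1
Why: Phosphonium-mediated direct conversion of a silyl ether into the bromide should act on the less hindered dimethyl-tert-butylsilyl ether and leave the bulkier diphenyl-tert-butylsilyl ether untouched.

Step 4
Reactants: 7 ethyl 2-(diethoxyphosphoryl)propanoate; 8 2-(trimethylsilyl)ethanol
Product: 9 2-(trimethylsilyl)ethyl 2-(diethoxyphosphoryl)propanoate
Conditions: DMAP (30 mol %), toluene, reflux with removal of EtOH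
Reagents that add atoms: none
Why: DMAP-catalysed transesterification of the enolisable phosphonoester, driven by distilling out ethanol, installs the fluoride-labile 2-(trimethylsilyl)ethyl ester.

Step 5
Reactants: 10 prop-2-yn-1-ol; 11 [2-(1,3-dioxolan-2-yl)ethyl]magnesium bromide
Product: 13 (2Z)-2-[2-(1,3-dioxolan-2-yl)ethyl]-3-iodoprop-2-en-1-ol, via alkenylmagnesium alkoxide 12 (not isolated)
Conditions: CuI (10 mol %), THF/Et2O, −10 °C to rt; then I2, −40 to 0 °C
Reagents that add atoms: iodine II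
Why: Copper-catalysed anti-carbomagnesiation of the propargylic alkoxide places the alkyl group on C8 and magnesium on C9 cis to the CH2O group through a five-membered chelate, and iodinolysis with retention should give the Z-iodide only.

Step 6
Reactants: 13 (2Z)-2-[2-(1,3-dioxolan-2-yl)ethyl]-3-iodoprop-2-en-1-ol; 14 ethynyltrimethylsilane
Product: 15 (2Z)-2-[2-(1,3-dioxolan-2-yl)ethyl]-5-(trimethylsilyl)pent-2-en-4-yn-1-ol
Conditions: Pd(PPh3)2Cl2 (3 mol %), CuI (5 mol %), i-Pr2NH, THF, rt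
Reagents that add atoms: none
Why: Sonogashira coupling of the alkenyl iodide proceeds with retention of alkene geometry and tolerates the free alcohol and the acetal.

Step 7
Reactants: 15 (2Z)-2-[2-(1,3-dioxolan-2-yl)ethyl]-5-(trimethylsilyl)pent-2-en-4-yn-1-ol
Product: 16 [(3Z)-4-(chloromethyl)-6-(1,3-dioxolan-2-yl)hex-3-en-1-yn-1-yl]trimethylsilane
Conditions: PPh3, hexachloroacetone, CH2Cl2, −20 to 0 °C
Reagents that add atoms: hexachloroacetone ClC(Cl)(Cl)C(=O)C(Cl)(Cl)Cl
Why: Appel-type chlorination under neutral conditions converts primary allylic alcohols into the unrearranged chlorides without alkene isomerisation.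

Step 8
Reactants: 16 [(3Z)-4-(chloromethyl)-6-(1,3-dioxolan-2-yl)hex-3-en-1-yn-1-yl]trimethylsilane; 6 {[(2E)-5-bromo-3-methylpent-2-en-1-yl]oxy}(tert-butyl)diphenylsilane
Product: 19 tert-butyl{[(2E,6S)-6-[4-(1,3-dioxolan-2-yl)but-1-en-2-yl]-3-methyloct-2-en-7-yn-1-yl]oxy}diphenylsilane, via Grignard reagent 17 (not isolated), via silylated enyne 18 (not isolated)
Conditions: 6, Mg, Et2O, rt (forms 17); added slowly to 16, copper thiophene-2-carboxylate (CuTC, 3 mol %), enantiopure BINOL-derived phosphoramidite ligand (3.3 mol %), CH2Cl2, −78 °C; then MeOH, K2CO3, rt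
Reagents that add atoms: none
Why: Copper-catalysed asymmetric allylic alkylation (SN2′) with a Grignard reagent, a reaction type established for enyne chlorides and for β-substituted allylic chlorides, forms C9–C11 at the alkynyl-bearing carbon, sets C9 (S, through the ligand enantiomer) and unveils the C8=C17 methylene; methanolic carbonate then removes the alkynyl silane.

Step 9
Reactants: 19 tert-butyl{[(2E,6S)-6-[4-(1,3-dioxolan-2-yl)but-1-en-2-yl]-3-methyloct-2-en-7-yn-1-yl]oxy}diphenylsilane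
Product: 22 (3E,5S,8E)-10-{[tert-butyl(diphenyl)silyl]oxy}-5-[4-(1,3-dioxolan-2-yl)but-1-en-2-yl]-4,8-dimethyldeca-3,8-dien-1-ol, via alkenylalane 20 (not isolated), via lithium alanate 21 (not isolated)
Conditions: Me3Al, Cp2ZrCl2 (25 mol %), CH2Cl2, 0 °C to rt; then n-BuLi, THF, −78 °C; ethylene oxide, −78 to 0 °C
Reagents that add atoms: trimethylaluminium C[Al](C)C; ethylene oxide C1CO1
Why: Negishi carboalumination (syn, methyl to C10) followed by epoxide opening by the alkenylalanate with retention gives the E-trisubstituted C10=C1 alkene with C9 trans to C2, so that C20 becomes the inside methyl of the later diene; the 1,1-disubstituted and trisubstituted alkenes should not carbometallate.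

Step 10
Reactants: 22 (3E,5S,8E)-10-{[tert-butyl(diphenyl)silyl]oxy}-5-[4-(1,3-dioxolan-2-yl)but-1-en-2-yl]-4,8-dimethyldeca-3,8-dien-1-ol
Product: 23 (5S,6E)-5-[(3E)-5-{[tert-butyl(diphenyl)silyl]oxy}-3-methylpent-3-en-1-yl]-9-hydroxy-6-methyl-4-methylidenenon-6-enal
Conditions: AcOH/THF/H2O (3:1:1), 45 °C
Reagents that add atoms: water O
Why: Mild acid-catalysed acetal hydrolysis frees the C5 aldehyde while the diphenyl-tert-butylsilyl ether and the skipped diene tolerate dilute acetic acid.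

Step 11
Reactants: 23 (5S,6E)-5-[(3E)-5-{[tert-butyl(diphenyl)silyl]oxy}-3-methylpent-3-en-1-yl]-9-hydroxy-6-methyl-4-methylidenenon-6-enal; 9 2-(trimethylsilyl)ethyl 2-(diethoxyphosphoryl)propanoate
Product: 24 2-(trimethylsilyl)ethyl (2E,7S,8E)-7-[(3E)-5-{[tert-butyl(diphenyl)silyl]oxy}-3-methylpent-3-en-1-yl]-11-hydroxy-2,8-dimethyl-6-methylideneundeca-2,8-dienoate
Conditions: LiCl, DBU, MeCN, 0 °C to rt
Reagents that add atoms: none
Why: Horner–Wadsworth–Emmons olefination under Masamune–Roush conditions should give the E-2-methyl-2-enoate (C6 trans to the ester), the geometry that later places the C19 methyl β and the carboxyl α on C4.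

Step 12
Reactants: 24 2-(trimethylsilyl)ethyl (2E,7S,8E)-7-[(3E)-5-{[tert-butyl(diphenyl)silyl]oxy}-3-methylpent-3-en-1-yl]-11-hydroxy-2,8-dimethyl-6-methylideneundeca-2,8-dienoate
Product: 25 2-(trimethylsilyl)ethyl (2E,7S,8E)-7-[(3E)-5-{[tert-butyl(diphenyl)silyl]oxy}-3-methylpent-3-en-1-yl]-2,8-dimethyl-6-methylidene-11-oxoundeca-2,8-dienoate
Conditions: Dess–Martin periodinane, NaHCO3, CH2Cl2, 0 °C; used at once
Reagents that add atoms: none
Why: Buffered Dess–Martin oxidation should give the β,γ-unsaturated aldehyde without migration of the C1=C10 double bond.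

Step 13
Reactants: 25 2-(trimethylsilyl)ethyl (2E,7S,8E)-7-[(3E)-5-{[tert-butyl(diphenyl)silyl]oxy}-3-methylpent-3-en-1-yl]-2,8-dimethyl-6-methylidene-11-oxoundeca-2,8-dienoate
Product: 27 2-(trimethylsilyl)ethyl (2E,7S,8E,10E)-11-acetoxy-7-[(3E)-5-{[tert-butyl(diphenyl)silyl]oxy}-3-methylpent-3-en-1-yl]-2,8-dimethyl-6-methylideneundeca-2,8,10-trienoate, via potassium dienolate 26 (not isolated)
Conditions: KOt-Bu, THF, −78 °C; then Ac2O, −78 °C
Reagents that add atoms: acetic anhydride CC(=O)OC(C)=O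
Why: Kinetic deprotonation at C2 to the potassium dienolate and O-acetylation at low temperature (the established E-selective route to 1-acyloxydienes) should give the (1E)-acetoxydiene while keeping the C1=C10 geometry from step 9.

Step 14
Reactants: 27 2-(trimethylsilyl)ethyl (2E,7S,8E,10E)-11-acetoxy-7-[(3E)-5-{[tert-butyl(diphenyl)silyl]oxy}-3-methylpent-3-en-1-yl]-2,8-dimethyl-6-methylideneundeca-2,8,10-trienoate
Product: 28 2-(trimethylsilyl)ethyl 3α-acetoxy-15-{[tert-butyl(diphenyl)silyl]oxy}labda-1,8(17),13E-trien-18-oate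
Conditions: toluene (0.01 M), BHT (cat.), silylated sealed tube, 170 °C
Reagents that add atoms: none
Why: Concerted, asynchronous thermal [4+2] cycloaddition of the electron-rich (1E,3E)-1-acetoxydiene with the tethered (E)-2-methyl-2-enoate (C5–C10 bonding ahead of C3–C4); the closest known reaction type is the intramolecular Diels–Alder reaction of 1,7,9-decatrienoates, here with a 1-acyloxydiene. Ring A is closed by the cycloaddition itself (both new σ bonds, suprafacial on diene and dienophile) and ring B by the four-carbon tether C6–C9 in a chair-like arrangement, so the fused bicyclo[4.4.0] core forms in one step. C4 follows from the E geometry of the enoate (ester cis to H5, C19 methyl cis to C6), and C3 from the E enol acetate combined with endo placement of the ester (acetoxy cis to the ester). C5 and C10 become trans-fused because in the ester-endo transition state the tether carbon C6 is exo while C9 is the outside diene substituent and the C20 methyl the inside one. The absolute sense is relayed from C9, whose side chain stays pseudo-equatorial and anti to the incoming dienophile. The step needs endo over exo selectivity (the weakest element, supported by the secondary-orbital preference of the ester and the chair tether) and an intact (E,E)-diene, which the stereodefined steps 9 and 13 provide; heating also has to outrun the reversible [1,5]-hydrogen shift from the inside methyl.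

Step 15
Reactants: 28 2-(trimethylsilyl)ethyl 3α-acetoxy-15-{[tert-butyl(diphenyl)silyl]oxy}labda-1,8(17),13E-trien-18-oate
Product: 29 2-(trimethylsilyl)ethyl 15-{[tert-butyl(diphenyl)silyl]oxy}-3α-hydroxylabda-1,8(17),13E-trien-18-oate
Conditions: K2CO3, MeOH, rt
Reagents that add atoms: none
Why: Base-catalysed methanolysis removes the allylic acetate, whereas the ester on quaternary C4 is too hindered to exchange.

Step 16
Reactants: 29 2-(trimethylsilyl)ethyl 15-{[tert-butyl(diphenyl)silyl]oxy}-3α-hydroxylabda-1,8(17),13E-trien-18-oate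
Product: 30 2-(trimethylsilyl)ethyl 15-{[tert-butyl(diphenyl)silyl]oxy}-3-oxolabda-8(17),13E-dien-18-oate
Conditions: Ru(C5Ph5)(CO)2Cl (5 mol %), KOt-Bu (6 mol %), toluene, rt to 50 °C
Reagents that add atoms: none
Why: Ruthenium-catalysed redox isomerisation of the allylic alcohol (alkoxide β-hydride elimination to a bound enone, then conjugate hydride return) moves the carbinol hydrogen to C1, so C1=C2 is saturated without an external reductant and the C8=C17 and C13=C14 alkenes, which cannot bind as alkoxides, should be left alone.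

Step 17
Reactants: 30 2-(trimethylsilyl)ethyl 15-{[tert-butyl(diphenyl)silyl]oxy}-3-oxolabda-8(17),13E-dien-18-oate
Product: 31 2-(trimethylsilyl)ethyl 15-{[tert-butyl(diphenyl)silyl]oxy}-3α-hydroxylabda-8(17),13E-dien-18-oate
Conditions: LiBH(s-Bu)3 (L-Selectride), THF, −78 °C; aqueous work-up
Reagents that add atoms: none
Why: Selectride reduction delivers hydride from the equatorial direction, away from the axial hydrogens on C1 and C5, and should give the axial 3α-alcohol as in 4,4-disubstituted 3-oxo terpenoids; the hindered ester is not reduced.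

Step 18
Reactants: 31 2-(trimethylsilyl)ethyl 15-{[tert-butyl(diphenyl)silyl]oxy}-3α-hydroxylabda-8(17),13E-dien-18-oate
Product: 32 2-(trimethylsilyl)ethyl 3α-acetoxy-15-{[tert-butyl(diphenyl)silyl]oxy}labda-8(17),13E-dien-18-oate
Conditions: Ac2O, DMAP, pyridine, rt to 40 °C
Reagents that add atoms: acetic anhydride CC(=O)OC(C)=O
Why: DMAP-catalysed acylation should acetylate the hindered axial secondary alcohol with retention at C3.

Step 19
Reactants: 32 2-(trimethylsilyl)ethyl 3α-acetoxy-15-{[tert-butyl(diphenyl)silyl]oxy}labda-8(17),13E-dien-18-oate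
Product: 33 3α-acetoxy-15-hydroxylabda-8(17),13E-dien-18-oic acid
Conditions: Bu4NF, THF, rt; dilute aqueous HCl work-up (pH 4)
Reagents that add atoms: none
Why: Fluoride-induced desilylation cleaves the C15 silyl ether and fragments the 2-(trimethylsilyl)ethyl ester (loss of ethene and Me3SiF), releasing alcohol and acid in one operation without touching the hindered acetate.

**Compound list**

1 | tert-butyl(but-3-yn-1-yloxy)dimethylsilane | C#CCCO[Si](C)(C)C(C)(C)C | starting material
2 | [(1E)-4-{[tert-butyl(dimethyl)silyl]oxy}-2-methylbut-1-en-1-yl]dimethylalane | C[Al](C)/C=C(\C)CCO[Si](C)(C)C(C)(C)C | intermediate (not isolated)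
3 | lithium butyl[(1E)-4-{[tert-butyl(dimethyl)silyl]oxy}-2-methylbut-1-en-1-yl]dimethylalanate | [Li+].CCCC[Al-](C)(C)/C=C(\C)CCO[Si](C)(C)C(C)(C)C | intermediate (not isolated)
4 | (2E)-5-{[tert-butyl(dimethyl)silyl]oxy}-3-methylpent-2-en-1-ol | OC/C=C(\C)CCO[Si](C)(C)C(C)(C)C | intermediate
5 | (2E)-5-{[tert-butyl(dimethyl)silyl]oxy}-1-{[tert-butyl(diphenyl)silyl]oxy}-3-methylpent-2-ene | CC(C)(C)[Si](C)(C)OCC/C(C)=C/CO[Si](c1ccccc1)(c1ccccc1)C(C)(C)C | intermediate
6 | {[(2E)-5-bromo-3-methylpent-2-en-1-yl]oxy}(tert-butyl)diphenylsilane | BrCC/C(C)=C/CO[Si](c1ccccc1)(c1ccccc1)C(C)(C)C | intermediate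
7 | ethyl 2-(diethoxyphosphoryl)propanoate | CCOC(=O)C(C)P(=O)(OCC)OCC | starting material
8 | 2-(trimethylsilyl)ethanol | C[Si](C)(C)CCO | starting material
9 | 2-(trimethylsilyl)ethyl 2-(diethoxyphosphoryl)propanoate | CCOP(=O)(OCC)C(C)C(=O)OCC[Si](C)(C)C | intermediate
10 | prop-2-yn-1-ol | C#CCO | starting material
11 | [2-(1,3-dioxolan-2-yl)ethyl]magnesium bromide (commercial THF solution) | Br[Mg]CCC1OCCO1 | starting material
12 | bromomagnesium (2Z)-3-(bromomagnesio)-2-[2-(1,3-dioxolan-2-yl)ethyl]prop-2-en-1-olate | Br[Mg]/C=C(/CCC1OCCO1)CO[Mg]Br | intermediate (not isolated)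
13 | (2Z)-2-[2-(1,3-dioxolan-2-yl)ethyl]-3-iodoprop-2-en-1-ol | OC/C(CCC1OCCO1)=C\I | intermediate
14 | ethynyltrimethylsilane | C#C[Si](C)(C)C | starting material
15 | (2Z)-2-[2-(1,3-dioxolan-2-yl)ethyl]-5-(trimethylsilyl)pent-2-en-4-yn-1-ol | OC/C(CCC1OCCO1)=C\C#C[Si](C)(C)C | intermediate
16 | [(3Z)-4-(chloromethyl)-6-(1,3-dioxolan-2-yl)hex-3-en-1-yn-1-yl]trimethylsilane | ClC/C(CCC1OCCO1)=C\C#C[Si](C)(C)C | intermediate
17 | [(3E)-5-{[tert-butyl(diphenyl)silyl]oxy}-3-methylpent-3-en-1-yl]magnesium bromide | Br[Mg]CC/C(C)=C/CO[Si](c1ccccc1)(c1ccccc1)C(C)(C)C | intermediate (not isolated)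
18 | tert-butyl{[(2E,6S)-6-[4-(1,3-dioxolan-2-yl)but-1-en-2-yl]-3-methyl-8-(trimethylsilyl)oct-2-en-7-yn-1-yl]oxy}diphenylsilane | C[Si](C)(C)C#C[C@@H](CC/C(C)=C/CO[Si](c1ccccc1)(c1ccccc1)C(C)(C)C)C(=C)CCC1OCCO1 | intermediate (not isolated)
19 | tert-butyl{[(2E,6S)-6-[4-(1,3-dioxolan-2-yl)but-1-en-2-yl]-3-methyloct-2-en-7-yn-1-yl]oxy}diphenylsilane | C#C[C@@H](CC/C(C)=C/CO[Si](c1ccccc1)(c1ccccc1)C(C)(C)C)C(=C)CCC1OCCO1 | intermediate
20 | {(1E,3S,6E)-8-{[tert-butyl(diphenyl)silyl]oxy}-3-[4-(1,3-dioxolan-2-yl)but-1-en-2-yl]-2,6-dimethylocta-1,6-dien-1-yl}dimethylalane | C[Al](C)/C=C(\C)[C@@H](CC/C(C)=C/CO[Si](c1ccccc1)(c1ccccc1)C(C)(C)C)C(=C)CCC1OCCO1 | intermediate (not isolated)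
21 | lithium butyl{(1E,3S,6E)-8-{[tert-butyl(diphenyl)silyl]oxy}-3-[4-(1,3-dioxolan-2-yl)but-1-en-2-yl]-2,6-dimethylocta-1,6-dien-1-yl}dimethylalanate | [Li+].CCCC[Al-](C)(C)/C=C(\C)[C@@H](CC/C(C)=C/CO[Si](c1ccccc1)(c1ccccc1)C(C)(C)C)C(=C)CCC1OCCO1 | intermediate (not isolated)
22 | (3E,5S,8E)-10-{[tert-butyl(diphenyl)silyl]oxy}-5-[4-(1,3-dioxolan-2-yl)but-1-en-2-yl]-4,8-dimethyldeca-3,8-dien-1-ol | OCC/C=C(\C)[C@@H](CC/C(C)=C/CO[Si](c1ccccc1)(c1ccccc1)C(C)(C)C)C(=C)CCC1OCCO1 | intermediate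
23 | (5S,6E)-5-[(3E)-5-{[tert-butyl(diphenyl)silyl]oxy}-3-methylpent-3-en-1-yl]-9-hydroxy-6-methyl-4-methylidenenon-6-enal | OCC/C=C(\C)[C@@H](CC/C(C)=C/CO[Si](c1ccccc1)(c1ccccc1)C(C)(C)C)C(=C)CCC=O | intermediate
24 | 2-(trimethylsilyl)ethyl (2E,7S,8E)-7-[(3E)-5-{[tert-butyl(diphenyl)silyl]oxy}-3-methylpent-3-en-1-yl]-11-hydroxy-2,8-dimethyl-6-methylideneundeca-2,8-dienoate | OCC/C=C(\C)[C@@H](CC/C(C)=C/CO[Si](c1ccccc1)(c1ccccc1)C(C)(C)C)C(=C)CC/C=C(\C)C(=O)OCC[Si](C)(C)C | intermediate
25 | 2-(trimethylsilyl)ethyl (2E,7S,8E)-7-[(3E)-5-{[tert-butyl(diphenyl)silyl]oxy}-3-methylpent-3-en-1-yl]-2,8-dimethyl-6-methylidene-11-oxoundeca-2,8-dienoate | O=CC/C=C(\C)[C@@H](CC/C(C)=C/CO[Si](c1ccccc1)(c1ccccc1)C(C)(C)C)C(=C)CC/C=C(\C)C(=O)OCC[Si](C)(C)C | intermediate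
26 | potassium (1E,3E)-dienolate of 25 | [K+].[O-]/C=C/C=C(\C)[C@@H](CC/C(C)=C/CO[Si](c1ccccc1)(c1ccccc1)C(C)(C)C)C(=C)CC/C=C(\C)C(=O)OCC[Si](C)(C)C | intermediate (not isolated)
27 | 2-(trimethylsilyl)ethyl (2E,7S,8E,10E)-11-acetoxy-7-[(3E)-5-{[tert-butyl(diphenyl)silyl]oxy}-3-methylpent-3-en-1-yl]-2,8-dimethyl-6-methylideneundeca-2,8,10-trienoate | CC(=O)O/C=C/C=C(\C)[C@@H](CC/C(C)=C/CO[Si](c1ccccc1)(c1ccccc1)C(C)(C)C)C(=C)CC/C=C(\C)C(=O)OCC[Si](C)(C)C | intermediate
28 | 2-(trimethylsilyl)ethyl 3α-acetoxy-15-{[tert-butyl(diphenyl)silyl]oxy}labda-1,8(17),13E-trien-18-oate (5α-H, 9β side chain, 10β-Me, 4β-Me) | C=C1CC[C@@H]2[C@](C)(C=C[C@@H](OC(C)=O)[C@@]2(C)C(=O)OCC[Si](C)(C)C)[C@H]1CC/C(C)=C/CO[Si](c1ccccc1)(c1ccccc1)C(C)(C)C | intermediate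
29 | 2-(trimethylsilyl)ethyl 15-{[tert-butyl(diphenyl)silyl]oxy}-3α-hydroxylabda-1,8(17),13E-trien-18-oate | C=C1CC[C@@H]2[C@](C)(C=C[C@@H](O)[C@@]2(C)C(=O)OCC[Si](C)(C)C)[C@H]1CC/C(C)=C/CO[Si](c1ccccc1)(c1ccccc1)C(C)(C)C | intermediate
30 | 2-(trimethylsilyl)ethyl 15-{[tert-butyl(diphenyl)silyl]oxy}-3-oxolabda-8(17),13E-dien-18-oate | C=C1CC[C@@H]2[C@](C)(CCC(=O)[C@@]2(C)C(=O)OCC[Si](C)(C)C)[C@H]1CC/C(C)=C/CO[Si](c1ccccc1)(c1ccccc1)C(C)(C)C | intermediate
31 | 2-(trimethylsilyl)ethyl 15-{[tert-butyl(diphenyl)silyl]oxy}-3α-hydroxylabda-8(17),13E-dien-18-oate | C=C1CC[C@@H]2[C@](C)(CC[C@@H](O)[C@@]2(C)C(=O)OCC[Si](C)(C)C)[C@H]1CC/C(C)=C/CO[Si](c1ccccc1)(c1ccccc1)C(C)(C)C | intermediate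
32 | 2-(trimethylsilyl)ethyl 3α-acetoxy-15-{[tert-butyl(diphenyl)silyl]oxy}labda-8(17),13E-dien-18-oate | C=C1CC[C@@H]2[C@](C)(CC[C@@H](OC(C)=O)[C@@]2(C)C(=O)OCC[Si](C)(C)C)[C@H]1CC/C(C)=C/CO[Si](c1ccccc1)(c1ccccc1)C(C)(C)C | intermediate
33 | 3α-acetoxy-15-hydroxylabda-8(17),13E-dien-18-oic acid, (3R,4S,5R,9S,10R) | C=C1CC[C@@H]2[C@](C)(CC[C@@H](OC(C)=O)[C@@]2(C)C(=O)O)[C@H]1CC/C(C)=C/CO | target

**Count.** Total: 19 steps. Longest linear sequence: 15 steps (steps 5–19 from prop-2-yn-1-ol 10; the branch through steps 1–3 and 8–19 is equally long).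

**Steps most likely to fail**

Step 14 (key cycloaddition). The cycloaddition may be slow at the fully substituted diene terminus, so that the reversible [1,5]-hydrogen shift from the C20 methyl competes and endo/exo discrimination erodes towards cis-fused adducts. The fallback uses a more reactive and more strongly endo-directing aldehyde dienophile. It sets out from hydroxy aldehyde 23: Wittig reaction with 2-(triphenylphosphoranylidene)propanal should give the hydroxy enal F1, and Dess–Martin oxidation then gives the dialdehyde F2. Its more acidic β,γ-unsaturated aldehyde is enol-acetylated (Ac2O, Et3N, DMAP) to the acetoxydiene enal F3. This should cyclise in toluene near 110 °C to the cycloadduct aldehyde F4. Pinnick oxidation gives the acid F5, and Steglich esterification (DCC, DMAP) with 2-(trimethylsilyl)ethanol 8 comes back to the route at cycloadduct 28.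

Step 8 (copper-catalysed allylic alkylation). Regiocontrol (attack at the CH2Cl carbon) and facial discrimination may erode for the Z-configured, β-substituted enyne chloride. The fallback replaces catalyst control by a stoichiometric chiral leaving group. It sets out from enynol 15, which is treated with 1-(naphthalen-1-yl)ethyl isocyanate (whichever enantiomer delivers the S centre at C9) to give the chiral carbamate F6. Deprotonation with MeLi, complexation with CuI and addition of the organolithium F7 (from bromide 6 and t-BuLi, Et2O, −78 °C) should transfer the alkyl group syn to the carbamate in an auxiliary-directed SN2′ displacement. This comes back to the route at silylated enyne 18, which is desilylated to 19 as in step 8.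

Step 16 (redox isomerisation). The hindered C3 alkoxide next to quaternary C4 may fail to bind the bulky ruthenium centre or to undergo β-hydride elimination, so the catalyst does not turn over, or the basic medium may start retro-Claisen opening of the β-keto ester. The fallback separates oxidation and reduction. It sets out from allylic alcohol 29: Dess–Martin oxidation gives the enone F8, and chemoselective conjugate reduction with Stryker's reagent [(Ph3P)CuH]6 in wet benzene comes back to the route at ketone 30, leaving the isolated alkenes untouched.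

Further compounds
F1 | step 14 | (2E,7S,8E)-7-[(3E)-5-{[tert-butyl(diphenyl)silyl]oxy}-3-methylpent-3-en-1-yl]-11-hydroxy-2,8-dimethyl-6-methylideneundeca-2,8-dienal | OCC/C=C(\C)[C@@H](CC/C(C)=C/CO[Si](c1ccccc1)(c1ccccc1)C(C)(C)C)C(=C)CC/C=C(\C)C=O
F2 | step 14 | (2E,7S,8E)-7-[(3E)-5-{[tert-butyl(diphenyl)silyl]oxy}-3-methylpent-3-en-1-yl]-2,8-dimethyl-6-methylideneundeca-2,8-dienedial | O=CC/C=C(\C)[C@@H](CC/C(C)=C/CO[Si](c1ccccc1)(c1ccccc1)C(C)(C)C)C(=C)CC/C=C(\C)C=O
F3 | step 14 | (1E,3E,5S,9E)-5-[(3E)-5-{[tert-butyl(diphenyl)silyl]oxy}-3-methylpent-3-en-1-yl]-4,10-dimethyl-6-methylidene-11-oxoundeca-1,3,9-trien-1-yl acetate | CC(=O)O/C=C/C=C(\C)[C@@H](CC/C(C)=C/CO[Si](c1ccccc1)(c1ccccc1)C(C)(C)C)C(=C)CC/C=C(\C)C=O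
F4 | step 14 | 3α-acetoxy-15-{[tert-butyl(diphenyl)silyl]oxy}labda-1,8(17),13E-trien-18-al | C=C1CC[C@@H]2[C@](C)(C=C[C@@H](OC(C)=O)[C@@]2(C)C=O)[C@H]1CC/C(C)=C/CO[Si](c1ccccc1)(c1ccccc1)C(C)(C)C
F5 | step 14 | 3α-acetoxy-15-{[tert-butyl(diphenyl)silyl]oxy}labda-1,8(17),13E-trien-18-oic acid | C=C1CC[C@@H]2[C@](C)(C=C[C@@H](OC(C)=O)[C@@]2(C)C(=O)O)[C@H]1CC/C(C)=C/CO[Si](c1ccccc1)(c1ccccc1)C(C)(C)C
F6 | step 8 | (2Z)-2-[2-(1,3-dioxolan-2-yl)ethyl]-5-(trimethylsilyl)pent-2-en-4-yn-1-yl [1-(naphthalen-1-yl)ethyl]carbamate (one enantiomer; the SMILES omits the configuration of the auxiliary) | CC(NC(=O)OC/C(CCC1OCCO1)=C\C#C[Si](C)(C)C)c1cccc2ccccc12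
F7 | step 8 | [(3E)-5-{[tert-butyl(diphenyl)silyl]oxy}-3-methylpent-3-en-1-yl]lithium | [Li]CC/C(C)=C/CO[Si](c1ccccc1)(c1ccccc1)C(C)(C)C
F8 | step 16 | 2-(trimethylsilyl)ethyl 15-{[tert-butyl(diphenyl)silyl]oxy}-3-oxolabda-1,8(17),13E-trien-18-oate | C=C1CC[C@@H]2[C@](C)(C=CC(=O)[C@@]2(C)C(=O)OCC[Si](C)(C)C)[C@H]1CC/C(C)=C/CO[Si](c1ccccc1)(c1ccccc1)C(C)(C)C
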